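**Retrosynthetic overview**

- Target: ring A is the 6,7-dimethoxybenzo ring, ring B the 1H-pyran ring (C1, O2, C3, C4), ring C the 2,4-dimethoxyphenyl ring. The C3=C4 enol ether is unveiled last by loss of benzenesulfinic acid from a 3-sulfonylisochroman.
- Feature used: without C3, ring B is the mirror-symmetric 5,6-dimethoxyphthalan (C1 and C4 both benzylic on ring A, joined through O2). C3, the carbon that carries the aroyl group, sits formally inserted into one benzylic C–O bond.
- Key disconnection: O2–C3 and C3–C4, both made in one step from the phthalan and a diazo keto sulfone by oxonium ylide formation and Stevens [1,2]-shift. Ring B is the only ring formed (five- to six-membered ring expansion); rings A and C are bought.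
- Phthalan: dimethyl 4,5-dimethoxyphthalate, reduction, then cyclodehydration. Diazo keto sulfone: 2,4-dimethoxyphenacyl bromide, sulfinate displacement, then diazo transfer.

Key step: step 5

Remark on the chemistry: the target is achiral, and the quaternary C3 centre made in step 5 is racemic and becomes sp2 in step 6. The phthalan is not made from 3,4-dimethoxybenzyl alcohol, formaldehyde and acid, because that alcohol self-condenses under acid (cyclotriveratrylene-type oligomers) and closure onto the arene would be a 5-endo process. Dimethyl 4,5-dimethoxyphthalate is assumed to be purchasable (4,5-dimethoxyphthalic anhydride would serve equally).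

**Step 1**
Reactants: 1 dimethyl 4,5-dimethoxyphthalate
Product: 2 (4,5-dimethoxy-1,2-phenylene)dimethanol
Conditions: LiAlH4, THF, 0 °C to reflux; then H2O, aq NaOH
Reagents that add atoms: none
Why: Hydride reduction of both aryl esters with LiAlH4 (ester-to-alcohol reduction) should give the benzylic diol cleanly, the aryl methyl ethers being inert to hydride.

**Step 2**
Reactants: 2 (4,5-dimethoxy-1,2-phenylene)dimethanol
Product: 4 5,6-dimethoxy-1,3-dihydroisobenzofuran, via monotosylate sodium alkoxide 3 (not isolated)
Conditions: NaH (2.2 equiv), THF, 0 °C; TsCl (1.0 equiv), 0 °C to rt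
Reagents that add atoms: none
Why: One-pot monotosylation and intramolecular Williamson etherification, in which the dialkoxide is sulfonylated once and the neighbouring alkoxide displaces the very reactive alkoxybenzylic tosylate in a 5-exo-tet closure faster than a second tosylation or intermolecular etherification, under base so that acid-induced oligomerisation is avoided.

**Step 3**
Reactants: 5 2-bromo-1-(2,4-dimethoxyphenyl)ethanone; 6 sodium benzenesulfinate
Product: 7 1-(2,4-dimethoxyphenyl)-2-(phenylsulfonyl)ethanone
Conditions: DMF, rt
Reagents that add atoms: none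
Why: SN2 displacement at the phenacyl carbon by the soft sulfur atom of the ambident sulfinate (sulfinate S-alkylation) should give the β-keto sulfone at room temperature without touching the aryl ethers.

**Step 4**
Reactants: 7 1-(2,4-dimethoxyphenyl)-2-(phenylsulfonyl)ethanone
Product: 8 2-diazo-1-(2,4-dimethoxyphenyl)-2-(phenylsulfonyl)ethanone
Conditions: 4-acetamidobenzenesulfonyl azide, Et3N, MeCN, 0 °C to rt
Reagents that add atoms: 4-acetamidobenzenesulfonyl azide, CC(=O)Nc1ccc(cc1)S(=O)(=O)N=[N+]=[N-]
Why: Regitz diazo transfer, in which the methylene flanked by ketone and sulfone is acidic enough for triethylamine and its carbanion attacks the terminal nitrogen of the sulfonyl azide and expels the sulfonamide to leave the diazo group.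

**Step 5**
Reactants: 4 5,6-dimethoxy-1,3-dihydroisobenzofuran (3 equiv, excess recovered); 8 2-diazo-1-(2,4-dimethoxyphenyl)-2-(phenylsulfonyl)ethanone
Product: 10 racemic (2,4-dimethoxyphenyl)[6,7-dimethoxy-3-(phenylsulfonyl)isochroman-3-yl]methanone, via oxonium ylide 9 (not isolated)
Conditions: Cu(hfacac)2 [copper bis(hexafluoroacetylacetonate)] (10 mol %), ClCH2CH2Cl, 80 °C, slow addition of 8 to 4 and catalyst, argon
Reagents that add atoms: none
Why: The divalent copper catalyst decomposes 8 with loss of N2 to a catalyst-bound, strongly electrophilic keto sulfonyl carbene, which is captured by the sp3 ether oxygen of 4 and released as oxonium ylide 9, its carbanion stabilised by the ketone and the sulfone. One of the two equivalent benzylic C–O bonds of 9, weakened by the para-methoxy group on ring A, then cleaves to a caged radical pair (or tight ion pair) that recombines at the ylide carbon, a Stevens [1,2]-shift that forms O2–C3 and C3–C4. Ring B is therefore closed not by an end-to-end cyclisation but by one-carbon ring expansion of the five-membered ether to the six-membered isochroman. The closest known reaction type is the copper- or rhodium-catalysed reaction of diazo carbonyl compounds with benzylic ethers and 2-aryl cyclic ethers such as 2-aryloxetanes, which proceeds by oxonium ylide formation and benzylic [1,2]-shift with ring expansion. C3 becomes a quaternary stereocentre with no chiral element present, so 10 should form as the racemate, which is immaterial because C3 is sp2 after step 6. The step needs ylide formation at the dialkyl ether oxygen to outrun benzylic C–H insertion, attack on the electron-rich arenes and capture by the ortho-methoxy oxygen of ring C: the ether oxygen is the most Lewis-basic site, copper carbenes with two acceptor groups prefer lone pairs to C–H bonds, an aryl methyl ether ylide has no good migrating group and reverts, 4 is kept in excess with 8 at low concentration, and the symmetry of 4 removes any choice between the two benzylic carbons.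

**Step 6**
Reactants: 10 racemic (2,4-dimethoxyphenyl)[6,7-dimethoxy-3-(phenylsulfonyl)isochroman-3-yl]methanone
Product: 11 (2,4-dimethoxyphenyl)(6,7-dimethoxy-1H-isochromen-3-yl)methanone
Conditions: DBU (2 equiv), toluene, 80 °C, argon
Reagents that add atoms: none
Why: Base-mediated β-elimination of benzenesulfinic acid from a 2-sulfonyl cyclic ether, in which the ring-oxygen lone pair assists departure of the axial sulfinate from C3 while DBU removes a benzylic C4 proton (C4 being the only neighbour of C3 that bears hydrogen), should give the C3=C4 enol ether conjugated with ring A and the ketone.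

**Compound list**

1 | dimethyl 4,5-dimethoxyphthalate | COC(=O)c1cc(OC)c(OC)cc1C(=O)OC | starting material
2 | (4,5-dimethoxy-1,2-phenylene)dimethanol | OCc1cc(OC)c(OC)cc1CO | intermediate
3 | sodium [2-(tosyloxymethyl)-4,5-dimethoxyphenyl]methanolate (monotosylate sodium alkoxide) | [Na+].[O-]Cc1cc(OC)c(OC)cc1COS(=O)(=O)c1ccc(C)cc1 | intermediate
4 | 5,6-dimethoxy-1,3-dihydroisobenzofuran | COc1cc2COCc2cc1OC | intermediate
5 | 2-bromo-1-(2,4-dimethoxyphenyl)ethanone | COc1ccc(C(=O)CBr)c(OC)c1 | starting material
6 | sodium benzenesulfinate | [Na+].[O-]S(=O)c1ccccc1 | starting material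
7 | 1-(2,4-dimethoxyphenyl)-2-(phenylsulfonyl)ethanone | COc1ccc(C(=O)CS(=O)(=O)c2ccccc2)c(OC)c1 | intermediate
8 | 2-diazo-1-(2,4-dimethoxyphenyl)-2-(phenylsulfonyl)ethanone | COc1ccc(C(=O)C(=[N+]=[N-])S(=O)(=O)c2ccccc2)c(OC)c1 | intermediate
9 | oxonium ylide: 5,6-dimethoxy-1,3-dihydroisobenzofuran-2-ium-2-yl [2-(2,4-dimethoxyphenyl)-2-oxo-1-(phenylsulfonyl)]ethanide | COc1ccc(C(=O)[C-](S(=O)(=O)c2ccccc2)[O+]2Cc3cc(OC)c(OC)cc3C2)c(OC)c1 | intermediate
10 | racemic (2,4-dimethoxyphenyl)[6,7-dimethoxy-3-(phenylsulfonyl)isochroman-3-yl]methanone | COc1ccc(C(=O)C2(S(=O)(=O)c3ccccc3)Cc3cc(OC)c(OC)cc3CO2)c(OC)c1 | intermediate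
11 | (2,4-dimethoxyphenyl)(6,7-dimethoxy-1H-isochromen-3-yl)methanone | COc1ccc(C(=O)C2=Cc3cc(OC)c(OC)cc3CO2)c(OC)c1 | target

**Step count**

Total steps: 6 (two branches of two steps each, then two steps after they join).
Longest linear sequence: 4 steps (steps 1, 2, 5, 6 or steps 3, 4, 5, 6).

**Steps most likely to fail**

1. Step 5. Carbene transfer may be diverted from the ether oxygen (insertion into the doubly activated benzylic C–H bonds of 4, capture by the ortho-methoxy group of ring C, Wolff rearrangement). Alternatively the doubly stabilised ylide may fail to rearrange, reverting or recombining through the enolate oxygen instead of carbon. The fallback makes the same two bonds one after the other by known reactions; it sets out from diol 2 and diazo compound 8 and returns at 10. Rh2(OAc)4-catalysed O–H insertion of the carbene from 8 into one hydroxyl of 2 (2 in excess, ClCH2CH2Cl, 40 °C) should form the O2–C3 bond and give racemic 2-{[2-(hydroxymethyl)-4,5-dimethoxybenzyl]oxy}-1-(2,4-dimethoxyphenyl)-2-(phenylsulfonyl)ethanone F1. MsCl and Et3N in CH2Cl2 at 0 °C should turn the remaining electron-rich benzylic alcohol into the benzylic chloride, racemic 2-{[2-(chloromethyl)-4,5-dimethoxybenzyl]oxy}-1-(2,4-dimethoxyphenyl)-2-(phenylsulfonyl)ethanone F2. K2CO3 in MeCN should then close ring B by intramolecular C-alkylation of the methine activated by ketone and sulfone (6-exo-tet, C3–C4 bond) to give 10.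

2. Step 6. The sulfinate may fail to leave, because ionisation at C3 is retarded by the adjacent carbonyl and the C4 protons are only benzylic. The electron-rich isochromene may also degrade under hot base or by aerial oxidation at C1. The fallback replaces elimination by reduction and dehydrogenation; it sets out from 10 and returns at 11. SmI2 (2 equiv, THF/MeOH, −78 °C) should cleave the C–S bond of the α-sulfonyl ketone reductively to racemic (2,4-dimethoxyphenyl)(6,7-dimethoxyisochroman-3-yl)methanone F3. Enolisation at C3, the only enolisable position (LDA, THF, −78 °C), and trapping with PhSeBr should give racemic (2,4-dimethoxyphenyl)[6,7-dimethoxy-3-(phenylselanyl)isochroman-3-yl]methanone F4. H2O2 in CH2Cl2 at 0 °C should oxidise it to the selenoxide (2,4-dimethoxyphenyl)[6,7-dimethoxy-3-(phenylseleninyl)isochroman-3-yl]methanone F5 (mixture of diastereomers). Its syn elimination can only run toward C4 and should deliver 11.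

3. Step 2. Intermolecular etherification or oligomerisation of the very reactive benzylic tosylate, or double tosylation, may compete with ring closure. The fallback avoids any benzylic leaving group by passing through the lactone oxidation level; it sets out from 2 and returns at 4. MnO2 in CH2Cl2 at rt should oxidise the diol to 5,6-dimethoxyisobenzofuran-1(3H)-one F6. DIBAL-H in CH2Cl2 at −78 °C should reduce it to the lactol, racemic 5,6-dimethoxy-1,3-dihydroisobenzofuran-1-ol F7. Et3SiH with BF3·OEt2 in CH2Cl2 at −78 °C should then remove the lactol hydroxyl by ionic hydrogenation to give 4.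

**Further compounds**

F1 | step 5 | racemic 2-{[2-(hydroxymethyl)-4,5-dimethoxybenzyl]oxy}-1-(2,4-dimethoxyphenyl)-2-(phenylsulfonyl)ethanone | COc1ccc(C(=O)C(OCc2cc(OC)c(OC)cc2CO)S(=O)(=O)c2ccccc2)c(OC)c1
F2 | step 5 | racemic 2-{[2-(chloromethyl)-4,5-dimethoxybenzyl]oxy}-1-(2,4-dimethoxyphenyl)-2-(phenylsulfonyl)ethanone | COc1ccc(C(=O)C(OCc2cc(OC)c(OC)cc2CCl)S(=O)(=O)c2ccccc2)c(OC)c1
F3 | step 6 | racemic (2,4-dimethoxyphenyl)(6,7-dimethoxyisochroman-3-yl)methanone | COc1ccc(C(=O)C2Cc3cc(OC)c(OC)cc3CO2)c(OC)c1
F4 | step 6 | racemic (2,4-dimethoxyphenyl)[6,7-dimethoxy-3-(phenylselanyl)isochroman-3-yl]methanone | COc1ccc(C(=O)C2([Se]c3ccccc3)Cc3cc(OC)c(OC)cc3CO2)c(OC)c1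
F5 | step 6 | (2,4-dimethoxyphenyl)[6,7-dimethoxy-3-(phenylseleninyl)isochroman-3-yl]methanone, mixture of diastereomers | COc1ccc(C(=O)C2([Se](=O)c3ccccc3)Cc3cc(OC)c(OC)cc3CO2)c(OC)c1
F6 | step 2 | 5,6-dimethoxyisobenzofuran-1(3H)-one | COc1cc2COC(=O)c2cc1OC
F7 | step 2 | racemic 5,6-dimethoxy-1,3-dihydroisobenzofuran-1-ol | COc1cc2COC(O)c2cc1OC
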